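Readings and results are simulated from invented constants; the scatter is artificial.

The examiner puts the maple run and its neighbours on the table and asks for the orders first.

| setting | maple | larch | oak | alder | birch |
|---|---|---|---|---|---|
| starting material | 1.00 M | 0.500 M | 1.00 M | 1.50 M | 1.00 M |
| partner | 0.800 M | 0.300 M | 1.60 M | 0.800 M | 0.800 M |
| free catalyst | 0.00500 M | 0.00500 M | 0.00500 M | 0.00500 M | 0.00500 M |
| time |  |  |  |  | 200 min |

| maple run: time / min | maple run: [target] / M | larch run: time / min | larch run: [target] / M | oak run: time / min | oak run: [target] / M | alder run: time / min | alder run: [target] / M |
|---|---|---|---|---|---|---|---|
| 2.2 | 0.032 | 2.2 | 0.022 | 2.2 | 0.054 | 2.2 | 0.043 |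
| 6.7 | 0.118 | 6.7 | 0.050 | 6.7 | 0.151 | 6.7 | 0.121 |
| 13 | 0.188 | 13 | 0.078 | 13 | 0.249 | 13 | 0.216 |
| 20 | 0.266 | 20 | 0.104 | 20 | 0.342 | 20 | 0.291 |
| 29 | 0.319 | 29 | 0.135 | 29 | 0.376 | 29 | 0.362 |
| 39 | 0.363 | 39 | 0.169 | 39 | 0.377 | 39 | 0.418 |
| 50 | 0.376 | 50 | 0.175 | 50 | 0.373 | 50 | 0.463 |

(standard deviation of a reading: 0.005 M)

- order of the initial rate in [partner], near the charge of the maple run, the rate being that where two percent of its starting material are target
- order of the initial rate in [starting material], near the charge of the maple run, the rate being that where two percent of its starting material are target (one fixed amount of target, the same in the runs compared)
- target in the birch run at 200 min, as a share of the starting material charged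

- Overall: starting material + partner -> target, with free catalyst as catalyst.
- Constant volume, constant temperature.
- An order is taken over about fifteen percent of the charge, up and down.

What do you look for? One number. I suppose that a turn of the catalyst is two waits in series, one for starting material and one for partner, with the rate being one over the time of a turn. I then ask what part of that time is left to the partner wait.

Why that part? If a wait shrinks in proportion to its concentration, the order in partner equals the part spent waiting for partner, and the order in starting material is what remains, so the two add to one.

How do you read it? The oak run holds twice the partner of the maple run and the same starting material. Its partner wait is therefore cut to half, and the maple target over the oak target equals one minus half the part sought. That ratio is 0.593 at the first reading and 0.781 at the second.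

Which do you trust? Neither alone. At the first reading the scatter is 15.6 % of the maple value. By the second, the oak run has made more target than the maple run and so has less starting material left, which pulls the ratio towards one. I take the mean, 0.687. I call 0.626 the partner share, the part of a catalyst turn spent waiting for partner. My orders are therefore 0.626 in partner and 0.374 in starting material.

Where is that weak? The series picture is assumed, so test it on a run not yet used. For the alder run it predicts 1.14 times the maple rate, and the alder target over the maple target, at the same two readings, gives a mean of 1.18.

And the birch run? The partner share speaks of early rates, so for 200 min I hold no number of my own.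

The forecast, which differs from my orders, gave 0.55 in partner, 0.3 in starting material and 37.7 %, holding that the birch run “should sit there at 200 min”.

The flask gives 0.69 in partner, 0.34 in starting material and 29.9 %.

    free catalyst + starting material → loaded catalyst + by-product (11.70 M⁻¹ min⁻¹)
    loaded catalyst + partner → target + free catalyst (6.960 M⁻¹ min⁻¹)
    target + partner → side product (0.01134 M⁻¹ min⁻¹)
    starting material → decomposed substrate (0.02820 min⁻¹)

With these constants, loaded catalyst makes up 67.8 % of the catalyst at the maple charge, and free catalyst the remainder. For the larch run, the partner share 0.626 puts the rate below the maple value by a factor 2.42, so 0.018 M min⁻¹ becomes 0.00744 M min⁻¹, against the simulated 0.0070 M min⁻¹. The birch run is low at 200 min because of the conversion of starting material into decomposed substrate: with that conversion taken away, its target stands at 61.2 % instead of 29.9 %.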